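## Analysis of the target

The target 29 (C30H22O15) is a linear chain of five benzene rings, A to E as read from left to right in the SMILES, joined only by four diaryl ether oxygens. It has no fused ring, no carbon–carbon bond between rings and no stereocentre, and the ether axes are not configurationally stable, so every selectivity question is one of regiochemistry. Ring A is a 3,5-dihydroxyphenyl group. Rings B and D each carry their two ether oxygens on the adjacent carbons C-1 and C-6, with hydroxyls at C-2 and C-4. Ring C has its ethers at C-1 and C-4 with hydroxyls at C-2 and C-6, and ring E is bound through C-1 with hydroxyls at C-2, C-4 and C-6. Eleven free phenols on five electron-rich rings make the compound prone to air oxidation, so the hydroxyls must stay masked until the last step and be released under neutral conditions. The difficulty lies in the ether bonds: four of the eight ether-bearing carbons (B C-1, C C-1, D C-1, E C-1) stand between two oxygen-bearing ortho carbons, so each of the four ethers has one doubly flanked end. The B–C and D–E ethers carry a third ortho oxygen on the partner ring (at B C-1 and D C-1), which makes them tri-ortho-substituted and a poor case for metal-mediated etherification. The strategy rests on ring D: its contiguous C-6 (O to ring E), C-1 (O to ring C) and C-2 (OH), with the further C-4 hydroxyl, is the pattern left when a nucleophile and an electrophile add across the triple bond of a 3,5-dioxygenated benzyne, the nucleophile going meta and the electrophile ortho to the flanking oxygen; ring B repeats the pattern.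

## Retrosynthetic reasoning

29 from 28. All eleven O–H bonds are traced back to benzyl ethers. Benzyl survives fluoride, phenoxides, aryl anions, copper catalysis with base and peracid, and is removed by hydrogenolysis, which leaves diaryl ethers alone. The forward step only has to be exhaustive.

28 from 19 and 27. The ring D C-1–O bond is cut. This is the central ether, and its oxygen sits on an unhindered carbon (ring C C-4 has hydrogens at C-3 and C-5). The cut therefore gives a hindered electrophile, iodide 19, and an unhindered, electron-rich nucleophile, phenol 27, the only polarity in which a copper-catalysed coupling is realistic. It divides the five rings two plus three and makes the route convergent. The forward reaction must couple a doubly flanked, electron-rich aryl iodide without reducing it.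

19 from 8, 14 and 15 (key disconnection). The ring D C-6–O bond and the C-1–I bond are cut together, which leads to aryne 17, phenoxide 16 (from 14) and the iodine donor 15. The oxygen of this ether belongs to the 2,6-disubstituted ring E phenol, and a flat, unencumbered aryne carbon accepts such a nucleophile where a metal centre would not. The cut also reduces the placing of four oxygens on ring D to the regiochemistry of one addition, since 8 already carries the C-2 and C-4 oxygens. The forward step must deliver the phenoxide to the aryne carbon remote from the flanking benzyloxy group and must trap anion 18 with iodine before it finds a proton.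

8 from 1 through 2 and 6. The C–Si bond is placed by directed ortho-metalation of carbamate 2 (through 3, 4 and 5). The carbamate of 6 is then exchanged for the triflate through silylphenol 7. In 2 the two positions between the carbamate and a benzyloxy group (C-2 and C-6) are equivalent by symmetry, so silicon can only arrive next to the carbamate on one kind of carbon, and the orientation of the aryne is fixed.

14 from 1 and 9 through 10 and 12. The C-1 hydroxyl of ring E is taken back to a formyl group (Dakin oxidation through formate 13). The formyl group is in turn removed by a Vilsmeier disconnection (through iminium salt 11) to the symmetrical triether 10, whose three free ring positions are equivalent, so the formylation has no regiochemical choice. 10 comes from 1 and one equivalent of 9. Phenol 1 thus supplies ring A, the aryne precursor and ring E.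

27 from 25. The ring C C-4 hydroxyl is likewise taken back to a formyl group (through formate 26). Carrying this oxygen as a carbon substituent distinguishes it from every benzyl ether without another protecting group, and keeps a second phenol out of the aryne and coupling steps.

25 from 24 and 1. The ring B C-1–O bond is cut with the same polarity argument: hindered iodide 24 and unhindered phenol 1.

24 from 8, 21 and 15. The ring B C-6–O and C-1–I bonds are cut as in the key disconnection, giving aryne 17 again, phenoxide 22 and anion 23. Ring B is ring D again, so triflate 8 and the same reaction serve both halves.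

21 from 20. The C-4 O–H bond is traced back to a benzyl ether. In 20 the C-4 benzyloxy group is the only one para to the formyl group, so a nucleophile that attacks a benzylic carbon expels the best-stabilised phenoxide there, and one step frees the flanked hydroxyl that the aryne step needs.

## Alternatives that were turned down

Alternative 1: The three C-4 oxygens of rings B, D and E are removed, leading back to A2, the permethylated pentamer with hydrogen at those positions. In the forward direction an iridium-catalysed C–H borylation would convert A2 into the tris(boronate) A1, whose three C–B bonds are then oxidised to C–O.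
- For: such borylation is governed by sterics, and in A2 the only ring hydrogens with two hydrogen neighbours are those at C-4 of rings B, D and E. The site selectivity is at least as dependable as the aryne regiochemistry of the chosen route, and the three rings could come from cheaper, less oxygenated building blocks.
- Against: A2 still contains all four ether bonds, including the two tri-ortho-substituted ones, and the plan does not say how they are made. Without the C-4 oxygens rings B and D are no longer 3,5-dioxygenated, so the aryne logic is lost and the hardest bonds fall back on metal coupling of hindered partners. The key step must reach completion at three sites on a large substrate. The methyl ethers leave eleven O–Me bonds to be cleaved by a strong Lewis acid on a sensitive product.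
- Comparison: the chosen route spends its key step on the ether bonds themselves and ends with a neutral hydrogenolysis.

Alternative 2: Ring A is disconnected across C1–C6 and C2–C3 (benzoate numbering of A3) into diene A4 and aryloxypropiolate A5, which already carries rings B and C. The forward step is a Diels–Alder addition followed by loss of one acetal methoxy group, which aromatises the adduct to benzoate A3.
- For: the polarisation of A4 and A5 fixes the orientation, the reaction type is better precedented than the phenoxide/iodine pairing chosen here, and ring A emerges with its three oxygens differentiated.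
- Against: ring A is the one ring that poses no problem. It is available as 1 and is attached in a single step (step 10). The ester of A3 has no counterpart in 29 and must be removed by hydrolysis and decarboxylation. A5 requires an electron-poor alkyne on the hindered ring B oxygen. The tri-ortho-substituted B–C ether must exist before the key step and is left to other chemistry. Mixed methyl and benzyl protection again ends in a Lewis-acid demethylation.
- Comparison: the chosen route reaches the same trimer stage (27) in fewer operations and makes the difficult B–C bond in its aryne step.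

Alternative 3: Ring C is disconnected across C1–C2 and C5–C6 into cyclobutenone A7, which carries rings D and E on its enol oxygen, and the doubly oxygenated alkyne A8, which carries rings A and B. On heating, A7 opens and adds across A8 in a (2+2) sense. A second four-electron ring opening and a six-electron closure then deliver A6, the assembled pentamer with a free C-2 hydroxyl and a C-6 silyl ether on ring C.
- For: this is the most convergent plan, since two dimers become the pentamer while the central ring is created. Neither ether bond of ring C has to be formed by coupling, a clear advantage over the two copper couplings at hindered iodides in the chosen route.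
- Against: A8 is an acetylene with oxygen on both carbons, one of them a hindered aryloxy group. Such alkynes are very labile and no dependable preparation exists at this size. With two donor oxygens the polarisation that directs the addition is weakened, so the orientation that places the aryloxy group between the hydroxyl and the silyl ether is not assured. A7 and A8 each presuppose a dimer in which a tri-ortho-substituted ether already exists, and nine benzyl ethers must survive the thermal cascade.
- Comparison: the chosen route gives up some convergence, but its components are each three steps or fewer from purchasable compounds, and the untested chemistry is confined to one intermolecular step that can be studied on 8 and 14 alone.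

Key step: step 7

Remark on the chemistry: in steps 7 and 9 the phenoxide is used as its potassium salt (KH, then KF/18-crown-6 in THF) so that no O–H donor and no acidic solvent is present when the aryl anion forms; 1, 9, 15 and 20 are taken as purchasable.

## Route

Step 1
Reactants: 1 3,5-bis(benzyloxy)phenol
Product: 2 3,5-bis(benzyloxy)phenyl N-isopropylcarbamate
Conditions: i-PrNCO, Et3N (cat.), CH2Cl2, rt
Reagents that add atoms: isopropyl isocyanate, CC(C)N=C=O
Why: Base-catalysed addition of the phenol to the isocyanate (carbamoylation) gives the N-monoalkyl carbamate, the strongest ortho-directing group on the ring and one that can later be removed by mild E1cB cleavage.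

Step 2
Reactants: 2 3,5-bis(benzyloxy)phenyl N-isopropylcarbamate
Product: 6 3,5-bis(benzyloxy)-2-(trimethylsilyl)phenyl N-isopropylcarbamate, via N-silyl carbamate 3 (not isolated), via aryllithium 4 (not isolated), via bis-silyl carbamate 5 (not isolated)
Conditions: TBSOTf, TMEDA, Et2O, 0 °C → rt; n-BuLi, TMEDA, −78 °C; TMSCl, −78 °C → rt; aq. NaHSO4
Reagents that add atoms: chlorotrimethylsilane, C[Si](C)(C)Cl
Why: Directed ortho-metalation: after N-silylation in the flask (which blocks N–H deprotonation and loss of isocyanate), n-BuLi/TMEDA removes the proton between the carbamate and a benzyloxy group (C-2 and C-6 are equivalent), the aryllithium is silylated and aqueous acid removes the N-silyl group. The carbamate outranks the ethers as a director, and the low temperature keeps benzylic lithiation and the anionic Fries shift out of play.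

Step 3
Reactants: 6 3,5-bis(benzyloxy)-2-(trimethylsilyl)phenyl N-isopropylcarbamate
Product: 8 3,5-bis(benzyloxy)-2-(trimethylsilyl)phenyl trifluoromethanesulfonate, via silylphenol 7 (not isolated)
Conditions: Et2NH, DBU, MeCN, 40 °C; then PhNTf2, rt
Reagents that add atoms: N-phenylbis(trifluoromethanesulfonimide), O=S(=O)(N(c1ccccc1)S(=O)(=O)C(F)(F)F)C(F)(F)F
Why: DBU deprotonates the carbamate N–H and the phenoxide is expelled (E1cB), the isocyanate being trapped by Et2NH; the 2-silylphenoxide is then triflated in the same flask by PhNTf2, a mild triflyl donor that does not protodesilylate the ring.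

Step 4
Reactants: 1 3,5-bis(benzyloxy)phenol; 9 benzyl bromide
Product: 10 1,3,5-tris(benzyloxy)benzene
Conditions: K2CO3, DMF, rt
Reagents that add atoms: none
Why: Williamson etherification of the single phenol; with a carbonate base in a dipolar aprotic solvent the phenoxide is alkylated on oxygen, and the product is the symmetrical triether whose three free ring positions are equivalent.

Step 5
Reactants: 10 1,3,5-tris(benzyloxy)benzene
Product: 12 2,4,6-tris(benzyloxy)benzaldehyde, via iminium chloride 11 (not isolated)
Conditions: POCl3, DMF, 0 °C → rt; then aq. NaOAc, rt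
Reagents that add atoms: N,N-dimethylformamide, CN(C)C=O; water, O
Why: Vilsmeier–Haack formylation: the chloroiminium ion made from DMF and POCl3 attacks the phloroglucinol triether at one of its three equivalent positions, the iminium group then deactivates the ring against a second attack, and buffered hydrolysis gives the aldehyde with the benzyl ethers intact.

Step 6
Reactants: 12 2,4,6-tris(benzyloxy)benzaldehyde
Product: 14 2,4,6-tris(benzyloxy)phenol, via aryl formate 13 (not isolated)
Conditions: mCPBA, CH2Cl2, 0 °C → rt; then K2CO3 (cat.), MeOH, rt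
Reagents that add atoms: 3-chloroperbenzoic acid, O=C(OO)c1cccc(Cl)c1
Why: Dakin-type Baeyer–Villiger oxidation: the very electron-rich aryl group migrates in the Criegee intermediate in preference to hydride, and the formate is cleaved by methanolysis to the hindered phenol.

Step 7
Reactants: 8 3,5-bis(benzyloxy)-2-(trimethylsilyl)phenyl trifluoromethanesulfonate; 14 2,4,6-tris(benzyloxy)phenol; 15 perfluorohexyl iodide
Product: 19 1,5-bis(benzyloxy)-2-iodo-3-[2,4,6-tris(benzyloxy)phenoxy]benzene (protected D–E iodide), via potassium phenoxide 16 (not isolated), via aryne 17 (not isolated), via arylpotassium 18 (not isolated)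
Conditions: KH, THF, 0 °C; then KF, 18-crown-6, slow addition of 8, THF, 0 °C → rt, dark
Reagents that add atoms: none
Why: Proposed new method: fluoride attacks silicon of 8 and triflate leaves (1,2-elimination), releasing aryne 17; its flanking benzyloxy group makes the remote aryne carbon (ring D C-6) the electrophilic one, because the charge that develops on the neighbouring carbon (ring D C-1) is stabilised inductively by the adjacent C–O bond, so phenoxide 16 adds at C-6 and gives aryl anion 18. Anion 18 then attacks iodine of 15 (halogen-philic substitution), and the perfluorohexyl anion that leaves collapses to a perfluoroalkene and fluoride. The closest known reaction type is the three-component 1,2-difunctionalisation of arynes from o-silylaryl triflates in which a nitrogen or sulfur nucleophile is paired with a halogen donor, together with the metal-free O-arylation of phenols by the same arynes; the pairing of a phenoxide with iodine transfer is the untested element. No ring is closed and no stereocentre is formed. Two selectivities are required: the regioselectivity of addition, secured by the single benzyloxy group flanking the triple bond (the second one is meta to the site of attack and has little say), and iodination in preference to protonation, secured by the preformed phenoxide, the absence of any O–H donor, an ether solvent and an excess of 15. The aryne carbon is unhindered, so the 2,6-disubstituted phenoxide reacts without a metal. Slow addition of 8 keeps the aryne concentration low so that 18 meets 15 and not a second aryne, and light is excluded to suppress electron transfer from 16 to 15.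

Step 8
Reactants: 20 3,4,5-tris(benzyloxy)benzaldehyde
Product: 21 3,5-bis(benzyloxy)-4-hydroxybenzaldehyde
Conditions: NaSEt (1.2 equiv), DMF, 70 °C; then aq. HCl
Reagents that add atoms: none
Why: Nucleophilic dealkylation of an aryl ether by a thiolate (SN2 at the benzylic carbon): only the C-4 ether is para to the formyl group, so its cleavage expels the best-stabilised phenoxide, and once that phenoxide has formed the ring is too electron-rich for a second cleavage; the thiolate adds to the aldehyde only reversibly.

Step 9
Reactants: 8 3,5-bis(benzyloxy)-2-(trimethylsilyl)phenyl trifluoromethanesulfonate; 21 3,5-bis(benzyloxy)-4-hydroxybenzaldehyde; 15 perfluorohexyl iodide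
Product: 24 3,5-bis(benzyloxy)-4-[3,5-bis(benzyloxy)-2-iodophenoxy]benzaldehyde (B–C iodide), via potassium phenoxide 22 (not isolated), via arylpotassium 23 (not isolated)
Conditions: KH (1.0 equiv), THF, 0 °C; then KF, 18-crown-6, slow addition of 8, THF, 0 → 40 °C, dark
Reagents that add atoms: none
Why: Proposed new method: the mechanism is that of step 7 (fluoride again releases aryne 17 from 8, phenoxide 22 adds at the carbon remote from the flanking benzyloxy group, anion 23 takes iodine from 15), and the closest known reaction type is again the aryne 1,2-difunctionalisation with a heteroatom nucleophile and a halogen donor. The formyl group makes 22 a weaker nucleophile, but as a vinylogous carboxylate it is also a poor electrophile, and the excess of 15 should take up anion 23 before it meets the aldehyde of product 24.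

Step 10
Reactants: 24 3,5-bis(benzyloxy)-4-[3,5-bis(benzyloxy)-2-iodophenoxy]benzaldehyde; 1 3,5-bis(benzyloxy)phenol
Product: 25 3,5-bis(benzyloxy)-4-{3,5-bis(benzyloxy)-2-[3,5-bis(benzyloxy)phenoxy]phenoxy}benzaldehyde (A–B–C aldehyde)
Conditions: CuI (cat.), picolinic acid, K3PO4, DMSO, 90 °C
Reagents that add atoms: none
Why: Ullmann-type diaryl ether synthesis with monovalent copper and a picolinate ligand: the hindered partner is the iodide and the nucleophile 1 is an unhindered phenol used in excess, the arrangement this coupling tolerates; the aldehyde is stable to K3PO4 in DMSO.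

Step 11
Reactants: 25 3,5-bis(benzyloxy)-4-{3,5-bis(benzyloxy)-2-[3,5-bis(benzyloxy)phenoxy]phenoxy}benzaldehyde
Product: 27 3,5-bis(benzyloxy)-4-{3,5-bis(benzyloxy)-2-[3,5-bis(benzyloxy)phenoxy]phenoxy}phenol (A–B–C phenol), via aryl formate 26 (not isolated)
Conditions: mCPBA, CH2Cl2, 0 °C → rt; then K2CO3 (cat.), MeOH–THF, rt
Reagents that add atoms: 3-chloroperbenzoic acid, O=C(OO)c1cccc(Cl)c1
Why: Dakin-type Baeyer–Villiger oxidation: the 3,4,5-trioxygenated aryl group migrates, and methanolysis of formate 26 unveils the ring C C-4 phenol; the other rings carry no free hydroxyl and should resist the peracid at this temperature.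

Step 12
Reactants: 19 1,5-bis(benzyloxy)-2-iodo-3-[2,4,6-tris(benzyloxy)phenoxy]benzene; 27 3,5-bis(benzyloxy)-4-{3,5-bis(benzyloxy)-2-[3,5-bis(benzyloxy)phenoxy]phenoxy}phenol
Product: 28 undecabenzyl ether of 29 (every hydroxyl of rings A to E benzylated)
Conditions: CuI (cat.), picolinic acid, K3PO4, DMSO–1,4-dioxane, 100 °C
Reagents that add atoms: none
Why: Ullmann-type coupling as in step 10: the C–I bond of 19 is activated by monovalent copper and the unhindered, electron-rich phenoxide of 27 (hydrogens on both ortho carbons) forms the ring D C-1–O bond; no other halide or free phenol is present, so only one ether can form.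

Step 13
Reactants: 28 undecabenzyl ether of 29
Product: 29 CNP0018313.0
Conditions: H2 (1–3 bar), Pd(OH)2/C, THF–MeOH, rt
Reagents that add atoms: none
Why: Hydrogenolysis of all eleven benzyl ethers over a palladium catalyst under neutral conditions; diaryl ether bonds are not cleaved and toluene is the only co-product, so the air-sensitive polyphenol should be obtained by filtration and evaporation under inert gas.

## Compound list

1 | 3,5-bis(benzyloxy)phenol | Oc1cc(OCc2ccccc2)cc(OCc2ccccc2)c1 | starting material
2 | 3,5-bis(benzyloxy)phenyl N-isopropylcarbamate | CC(C)NC(=O)Oc1cc(OCc2ccccc2)cc(OCc2ccccc2)c1 | intermediate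
3 | 3,5-bis(benzyloxy)phenyl N-(tert-butyldimethylsilyl)-N-isopropylcarbamate | CC(C)N(C(=O)Oc1cc(OCc2ccccc2)cc(OCc2ccccc2)c1)[Si](C)(C)C(C)(C)C | intermediate (not isolated)
4 | 2,4-bis(benzyloxy)-6-{[tert-butyldimethylsilyl(isopropyl)carbamoyl]oxy}phenyllithium | [Li]c1c(OC(=O)N(C(C)C)[Si](C)(C)C(C)(C)C)cc(OCc2ccccc2)cc1OCc1ccccc1 | intermediate (not isolated)
5 | 3,5-bis(benzyloxy)-2-(trimethylsilyl)phenyl N-(tert-butyldimethylsilyl)-N-isopropylcarbamate | C[Si](C)(C)c1c(OC(=O)N(C(C)C)[Si](C)(C)C(C)(C)C)cc(OCc2ccccc2)cc1OCc1ccccc1 | intermediate (not isolated)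
6 | 3,5-bis(benzyloxy)-2-(trimethylsilyl)phenyl N-isopropylcarbamate | C[Si](C)(C)c1c(OC(=O)NC(C)C)cc(OCc2ccccc2)cc1OCc1ccccc1 | intermediate
7 | 3,5-bis(benzyloxy)-2-(trimethylsilyl)phenol | C[Si](C)(C)c1c(O)cc(OCc2ccccc2)cc1OCc1ccccc1 | intermediate (not isolated)
8 | 3,5-bis(benzyloxy)-2-(trimethylsilyl)phenyl trifluoromethanesulfonate | C[Si](C)(C)c1c(OCc2ccccc2)cc(OCc2ccccc2)cc1OS(=O)(=O)C(F)(F)F | intermediate
9 | benzyl bromide | BrCc1ccccc1 | starting material
10 | 1,3,5-tris(benzyloxy)benzene | c1c(OCc2ccccc2)cc(OCc2ccccc2)cc1OCc1ccccc1 | intermediate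
11 | N,N-dimethyl-[2,4,6-tris(benzyloxy)phenyl]methaniminium chloride | C[N+](C)=Cc1c(OCc2ccccc2)cc(OCc2ccccc2)cc1OCc1ccccc1.[Cl-] | intermediate (not isolated)
12 | 2,4,6-tris(benzyloxy)benzaldehyde | O=Cc1c(OCc2ccccc2)cc(OCc2ccccc2)cc1OCc1ccccc1 | intermediate
13 | 2,4,6-tris(benzyloxy)phenyl formate | O=COc1c(OCc2ccccc2)cc(OCc2ccccc2)cc1OCc1ccccc1 | intermediate (not isolated)
14 | 2,4,6-tris(benzyloxy)phenol | Oc1c(OCc2ccccc2)cc(OCc2ccccc2)cc1OCc1ccccc1 | intermediate
15 | perfluorohexyl iodide | FC(F)(F)C(F)(F)C(F)(F)C(F)(F)C(F)(F)C(F)(F)I | starting material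
16 | potassium 2,4,6-tris(benzyloxy)phenoxide | [K+].[O-]c1c(OCc2ccccc2)cc(OCc2ccccc2)cc1OCc1ccccc1 | intermediate (not isolated)
17 | 3,5-bis(benzyloxy)benzyne | C1#CC(OCc2ccccc2)=CC(OCc2ccccc2)=C1 | intermediate (not isolated)
18 | 2,4-bis(benzyloxy)-6-[2,4,6-tris(benzyloxy)phenoxy]phenylpotassium | [K]c1c(OCc2ccccc2)cc(OCc2ccccc2)cc1Oc1c(OCc2ccccc2)cc(OCc2ccccc2)cc1OCc1ccccc1 | intermediate (not isolated)
19 | 1,5-bis(benzyloxy)-2-iodo-3-[2,4,6-tris(benzyloxy)phenoxy]benzene | Ic1c(OCc2ccccc2)cc(OCc2ccccc2)cc1Oc1c(OCc2ccccc2)cc(OCc2ccccc2)cc1OCc1ccccc1 | intermediate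
20 | 3,4,5-tris(benzyloxy)benzaldehyde | O=Cc1cc(OCc2ccccc2)c(OCc2ccccc2)c(OCc2ccccc2)c1 | starting material
21 | 3,5-bis(benzyloxy)-4-hydroxybenzaldehyde | O=Cc1cc(OCc2ccccc2)c(O)c(OCc2ccccc2)c1 | intermediate
22 | potassium 2,6-bis(benzyloxy)-4-formylphenoxide | [K+].[O-]c1c(OCc2ccccc2)cc(C=O)cc1OCc1ccccc1 | intermediate (not isolated)
23 | 2,4-bis(benzyloxy)-6-[2,6-bis(benzyloxy)-4-formylphenoxy]phenylpotassium | [K]c1c(OCc2ccccc2)cc(OCc2ccccc2)cc1Oc1c(OCc2ccccc2)cc(C=O)cc1OCc1ccccc1 | intermediate (not isolated)
24 | 3,5-bis(benzyloxy)-4-[3,5-bis(benzyloxy)-2-iodophenoxy]benzaldehyde | O=Cc1cc(OCc2ccccc2)c(Oc2cc(OCc3ccccc3)cc(OCc3ccccc3)c2I)c(OCc2ccccc2)c1 | intermediate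
25 | 3,5-bis(benzyloxy)-4-{3,5-bis(benzyloxy)-2-[3,5-bis(benzyloxy)phenoxy]phenoxy}benzaldehyde | O=Cc1cc(OCc2ccccc2)c(Oc2cc(OCc3ccccc3)cc(OCc3ccccc3)c2Oc2cc(OCc3ccccc3)cc(OCc3ccccc3)c2)c(OCc2ccccc2)c1 | intermediate
26 | 3,5-bis(benzyloxy)-4-{3,5-bis(benzyloxy)-2-[3,5-bis(benzyloxy)phenoxy]phenoxy}phenyl formate | O=COc1cc(OCc2ccccc2)c(Oc2cc(OCc3ccccc3)cc(OCc3ccccc3)c2Oc2cc(OCc3ccccc3)cc(OCc3ccccc3)c2)c(OCc2ccccc2)c1 | intermediate (not isolated)
27 | 3,5-bis(benzyloxy)-4-{3,5-bis(benzyloxy)-2-[3,5-bis(benzyloxy)phenoxy]phenoxy}phenol | Oc1cc(OCc2ccccc2)c(Oc2cc(OCc3ccccc3)cc(OCc3ccccc3)c2Oc2cc(OCc3ccccc3)cc(OCc3ccccc3)c2)c(OCc2ccccc2)c1 | intermediate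
28 | undecabenzyl ether of 29 | c1ccccc1COc1cc(OCc2ccccc2)cc(Oc2c(OCc3ccccc3)cc(OCc3ccccc3)cc2Oc2c(OCc3ccccc3)cc(Oc3c(OCc4ccccc4)cc(OCc4ccccc4)cc3Oc3c(OCc4ccccc4)cc(OCc4ccccc4)cc3OCc3ccccc3)cc2OCc2ccccc2)c1 | intermediate
29 | CNP0018313.0 | Oc1cc(O)cc(Oc2c(O)cc(O)cc2Oc2c(O)cc(Oc3c(O)cc(O)cc3Oc3c(O)cc(O)cc3O)cc2O)c1 | target

## Step count and least certain steps

Total: 13 steps. Longest linear sequence: 8 steps (1 → 2 → 6 → 8 → 24 → 25 → 27 → 28 → 29).

Step 7 (key step, new method). The likeliest failure is protonation of anion 18 outrunning iodine transfer, by traces of water or by a benzylic C–H of a neighbouring benzyl ether. Other risks are electron transfer from the electron-rich phenoxide 16 to 15, leading to perfluoroalkylation of the phenoxide ring, and attack of 16 on sulfur of triflate 8. The fallback uses known chemistry, sets out from 14 and returns at 19. Commercial 2,4,6-trifluoronitrobenzene is treated with two equivalents of benzyl alcohol and NaH (THF–DMF, −20 → 0 °C); two successive nucleophilic aromatic substitutions, para and then ortho to the nitro group, give 1,5-bis(benzyloxy)-3-fluoro-2-nitrobenzene F1, to be separated from any isomer in which both ortho fluorines have been replaced. The remaining ortho fluorine is displaced by 14 (K2CO3, DMF, 70 °C) to give the nitro diaryl ether 1,5-bis(benzyloxy)-2-nitro-3-[2,4,6-tris(benzyloxy)phenoxy]benzene F2. Reduction with Fe and NH4Cl in aqueous ethanol gives 2,4-bis(benzyloxy)-6-[2,4,6-tris(benzyloxy)phenoxy]aniline F3. Diazotisation with NaNO2 and p-toluenesulfonic acid in the presence of KI (MeCN–water, 10 °C → rt) passes through the diazonium tosylate F4 and gives 19 by Sandmeyer-type iodination.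

Step 9 (new method). In addition to the risks of step 7, the formyl-stabilised phenoxide 22 may add so slowly that aryne 17 is consumed by fluoride, by solvent or by itself, and anion 23 may add to the aldehyde of product 24. The fallback uses known chemistry, sets out from 21 and returns at 24. Compound 21 displaces the fluorine of F1 (made as above; Cs2CO3, DMF, 90 °C) to give 3,5-bis(benzyloxy)-4-[3,5-bis(benzyloxy)-2-nitrophenoxy]benzaldehyde F5. Reduction with Fe and NH4Cl gives 4-[2-amino-3,5-bis(benzyloxy)phenoxy]-3,5-bis(benzyloxy)benzaldehyde F6, which is used at once because amine and aldehyde can condense. Diazotisation and iodination as above, through the diazonium tosylate F7, give 24.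

Step 12. Bond formation at the doubly flanked, electron-rich C–I bond of 19 may be so slow that hydrodeiodination of 19 and oxidative decay of the phenoxide of 27 take over; poor solubility of the two large fragments adds to this. The fallback reverses the polarity so that the hindered ring is the nucleophile and an aryne is the electrophile; it sets out from 19 and 27 and returns at 28. Hydroxylation of 19 (Pd2(dba)3, t-BuXPhos, KOH, 1,4-dioxane–water, 100 °C; zerovalent palladium) gives 2,4-bis(benzyloxy)-6-[2,4,6-tris(benzyloxy)phenoxy]phenol F8. Phenol 27 is taken through the operations of steps 1 to 3: the N-isopropylcarbamate of 27 F9, its ring C C-3 trimethylsilyl derivative F10 (lithiation between the carbamate and the C-2 benzyloxy group), and the silyl triflate F11 with the triflate at ring C C-4. CsF in MeCN–toluene releases the ring C aryne F12; the phenoxide of F8 adds at C-4, remote from the C-2 benzyloxy group, and the anion at C-3 is protonated, giving 28.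

Step 10. The failure mode is that of step 12 (slow coupling, hydrodeiodination of 24), although the small phenol 1 can be used in excess. The fallback sets out from 24 and returns at 25. Miyaura borylation (B2pin2, Pd2(dba)3, XPhos, KOAc, 1,4-dioxane, 100 °C) gives the pinacol boronate F13 with boron in place of iodine. Oxidation with trimethylamine N-oxide (THF, 50 °C), which leaves the aldehyde alone, gives 3,5-bis(benzyloxy)-4-[3,5-bis(benzyloxy)-2-hydroxyphenoxy]benzaldehyde F14. Treatment of F14 with 8 and CsF in MeCN at rt is the known O-arylation of a phenol by an aryne: the phenoxide adds to 17 at the carbon remote from the benzyloxy group and the anion is protonated, so ring A is attached directly and 25 results.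

Step 8. Cleavage may not stay at the C-4 ether (competing attack on a C-3 benzyl group), or the thiolate may be held back as the hemithioacetal of the aldehyde so that conversion stalls. The fallback builds the pattern by protection instead of selective cleavage; it sets out from 9 and commercial 3,4,5-trihydroxybenzaldehyde, replaces step 8 and returns at 21. The most acidic hydroxyl, at C-4, is alkylated with one equivalent of allyl bromide (NaHCO3, NaI cat., DMF, 40 °C) to give 4-(allyloxy)-3,5-dihydroxybenzaldehyde F15. The two remaining hydroxyls are benzylated with two equivalents of 9 (K2CO3, DMF, 50 °C) to give 4-(allyloxy)-3,5-bis(benzyloxy)benzaldehyde F16. Deallylation with Pd(PPh3)4 and morpholine in THF at rt (zerovalent palladium) gives 21.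

Step 2. n-BuLi may deprotonate a benzylic O–CH2 group (followed by Wittig rearrangement) or the position between the two benzyloxy groups, and the lithiated carbamate may undergo the anionic Fries shift if it warms. The fallback avoids deprotonation altogether; it sets out from 1, returns at 8 and replaces steps 1 to 3. Bromination of 1 with N-bromosuccinimide (CH2Cl2, −78 °C) gives 3,5-bis(benzyloxy)-2-bromophenol F17, to be separated from any para isomer. Hexamethyldisilazane in refluxing THF gives its trimethylsilyl ether F18. n-BuLi in THF at −100 °C effects bromine–lithium exchange and the retro-Brook shift of silicon from oxygen to carbon, and the resulting lithium salt of 7 is triflated in the same flask with Tf2O to give 8.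

## Further compounds

F1 | step 7 | 1,5-bis(benzyloxy)-3-fluoro-2-nitrobenzene | [O-][N+](=O)c1c(F)cc(OCc2ccccc2)cc1OCc1ccccc1
F2 | step 7 | 1,5-bis(benzyloxy)-2-nitro-3-[2,4,6-tris(benzyloxy)phenoxy]benzene | [O-][N+](=O)c1c(OCc2ccccc2)cc(OCc2ccccc2)cc1Oc1c(OCc2ccccc2)cc(OCc2ccccc2)cc1OCc1ccccc1
F3 | step 7 | 2,4-bis(benzyloxy)-6-[2,4,6-tris(benzyloxy)phenoxy]aniline | Nc1c(OCc2ccccc2)cc(OCc2ccccc2)cc1Oc1c(OCc2ccccc2)cc(OCc2ccccc2)cc1OCc1ccccc1
F4 | step 7 | 2,4-bis(benzyloxy)-6-[2,4,6-tris(benzyloxy)phenoxy]benzenediazonium 4-methylbenzenesulfonate | Cc1ccc(cc1)S(=O)(=O)[O-].N#[N+]c1c(OCc2ccccc2)cc(OCc2ccccc2)cc1Oc1c(OCc2ccccc2)cc(OCc2ccccc2)cc1OCc1ccccc1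
F5 | step 9 | 3,5-bis(benzyloxy)-4-[3,5-bis(benzyloxy)-2-nitrophenoxy]benzaldehyde | O=Cc1cc(OCc2ccccc2)c(Oc2cc(OCc3ccccc3)cc(OCc3ccccc3)c2[N+](=O)[O-])c(OCc2ccccc2)c1
F6 | step 9 | 4-[2-amino-3,5-bis(benzyloxy)phenoxy]-3,5-bis(benzyloxy)benzaldehyde | O=Cc1cc(OCc2ccccc2)c(Oc2cc(OCc3ccccc3)cc(OCc3ccccc3)c2N)c(OCc2ccccc2)c1
F7 | step 9 | 2,4-bis(benzyloxy)-6-[2,6-bis(benzyloxy)-4-formylphenoxy]benzenediazonium 4-methylbenzenesulfonate | Cc1ccc(cc1)S(=O)(=O)[O-].O=Cc1cc(OCc2ccccc2)c(Oc2cc(OCc3ccccc3)cc(OCc3ccccc3)c2[N+]#N)c(OCc2ccccc2)c1
F8 | step 12 | 2,4-bis(benzyloxy)-6-[2,4,6-tris(benzyloxy)phenoxy]phenol | Oc1c(OCc2ccccc2)cc(OCc2ccccc2)cc1Oc1c(OCc2ccccc2)cc(OCc2ccccc2)cc1OCc1ccccc1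
F9 | step 12 | N-isopropylcarbamate of 27 | CC(C)NC(=O)Oc1cc(OCc2ccccc2)c(Oc2cc(OCc3ccccc3)cc(OCc3ccccc3)c2Oc2cc(OCc3ccccc3)cc(OCc3ccccc3)c2)c(OCc2ccccc2)c1
F10 | step 12 | N-isopropylcarbamate of 27 with trimethylsilyl at ring C C-3 | CC(C)NC(=O)Oc1c([Si](C)(C)C)c(OCc2ccccc2)c(Oc2cc(OCc3ccccc3)cc(OCc3ccccc3)c2Oc2cc(OCc3ccccc3)cc(OCc3ccccc3)c2)c(OCc2ccccc2)c1
F11 | step 12 | triflate of 27 with trimethylsilyl at ring C C-3 | O=S(=O)(Oc1c([Si](C)(C)C)c(OCc2ccccc2)c(Oc2cc(OCc3ccccc3)cc(OCc3ccccc3)c2Oc2cc(OCc3ccccc3)cc(OCc3ccccc3)c2)c(OCc2ccccc2)c1)C(F)(F)F
F12 | step 12 | ring C aryne of the A–B–C trimer (C-3/C-4 didehydro) | C1#CC(OCc2ccccc2)=C(Oc2cc(OCc3ccccc3)cc(OCc3ccccc3)c2Oc2cc(OCc3ccccc3)cc(OCc3ccccc3)c2)C(OCc2ccccc2)=C1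
F13 | step 10 | 3,5-bis(benzyloxy)-4-[3,5-bis(benzyloxy)-2-(4,4,5,5-tetramethyl-1,3,2-dioxaborolan-2-yl)phenoxy]benzaldehyde | O=Cc1cc(OCc2ccccc2)c(Oc2cc(OCc3ccccc3)cc(OCc3ccccc3)c2B2OC(C)(C)C(C)(C)O2)c(OCc2ccccc2)c1
F14 | step 10 | 3,5-bis(benzyloxy)-4-[3,5-bis(benzyloxy)-2-hydroxyphenoxy]benzaldehyde | O=Cc1cc(OCc2ccccc2)c(Oc2cc(OCc3ccccc3)cc(OCc3ccccc3)c2O)c(OCc2ccccc2)c1
F15 | step 8 | 4-(allyloxy)-3,5-dihydroxybenzaldehyde | O=Cc1cc(O)c(OCC=C)c(O)c1
F16 | step 8 | 4-(allyloxy)-3,5-bis(benzyloxy)benzaldehyde | O=Cc1cc(OCc2ccccc2)c(OCC=C)c(OCc2ccccc2)c1
F17 | step 2 | 3,5-bis(benzyloxy)-2-bromophenol | Oc1cc(OCc2ccccc2)cc(OCc2ccccc2)c1Br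
F18 | step 2 | [3,5-bis(benzyloxy)-2-bromophenoxy]trimethylsilane | C[Si](C)(C)Oc1cc(OCc2ccccc2)cc(OCc2ccccc2)c1Br
A1 | alternative 1 | tris(pinacolboronate) of the permethylated pentamer (boron at C-4 of rings B, D and E) | COc1cc(OC)cc(Oc2c(OC)cc(B3OC(C)(C)C(C)(C)O3)cc2Oc2c(OC)cc(Oc3c(OC)cc(B4OC(C)(C)C(C)(C)O4)cc3Oc3c(OC)cc(B4OC(C)(C)C(C)(C)O4)cc3OC)cc2OC)c1
A2 | alternative 1 | permethylated pentamer with hydrogen at C-4 of rings B, D and E | COc1cc(OC)cc(Oc2c(OC)cccc2Oc2c(OC)cc(Oc3c(OC)cccc3Oc3c(OC)cccc3OC)cc2OC)c1
A3 | alternative 2 | methyl 2-aryloxy-4-hydroxy-6-methoxybenzoate carrying rings B and C | COC(=O)c1c(OC)cc(O)cc1Oc1c(OC)cc(OC)cc1Oc1c(OC)cc(OCc2ccccc2)cc1OC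
A4 | alternative 2 | 1,1-dimethoxy-3-(trimethylsilyloxy)buta-1,3-diene | COC(OC)=CC(=C)O[Si](C)(C)C
A5 | alternative 2 | methyl 3-aryloxypropiolate carrying rings B and C | COC(=O)C#COc1c(OC)cc(OC)cc1Oc1c(OC)cc(OCc2ccccc2)cc1OC
A6 | alternative 3 | protected pentamer with free C-2 hydroxyl and C-6 triisopropylsilyl ether on ring C | Oc1cc(Oc2c(OCc3ccccc3)cc(OCc3ccccc3)cc2Oc2c(OCc3ccccc3)cc(OCc3ccccc3)cc2OCc2ccccc2)cc(O[Si](C(C)C)(C(C)C)C(C)C)c1Oc1cc(OCc2ccccc2)cc(OCc2ccccc2)c1Oc1cc(OCc2ccccc2)cc(OCc2ccccc2)c1
A7 | alternative 3 | 3-aryloxycyclobut-2-enone carrying rings D and E | O=C1C=C(Oc2c(OCc3ccccc3)cc(OCc3ccccc3)cc2Oc2c(OCc3ccccc3)cc(OCc3ccccc3)cc2OCc2ccccc2)C1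
A8 | alternative 3 | 1-aryloxy-2-(triisopropylsilyloxy)ethyne carrying rings A and B | CC(C)[Si](C(C)C)(C(C)C)OC#COc1cc(OCc2ccccc2)cc(OCc2ccccc2)c1Oc1cc(OCc2ccccc2)cc(OCc2ccccc2)c1
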